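**Retrosynthetic overview**
- The ten-membered ring is closed last, by ring-closing metathesis at C1=C10 (ring-cis, E), followed only by desilylation.
- The C8 angelate comes from Mitsunobu inversion of an (8S)-alcohol.
- Key bond C7–C8: intermolecular zinc Barbier allylation of methyl 2-methylidene-4-oxobutanoate with a 3-(bromomethyl)butenolide. This sets C7 and C8 and creates the exo-methylene.
- The bromomethylbutenolide comes from L-tartaric diamide (C5 and C6 from the chiral pool) by mono-Grignard addition, methylenation, (Z)-Wittig/lactonisation and a seleno-Michael–aldol hydroxymethylation.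
- Ring order: γ-lactone first (step 7), carbocycle last (step 16).

Assumption: (+)-N,N,N′,N′-tetramethyl-L-tartaramide, but-3-enylmagnesium bromide, methyl 2-(bromomethyl)acrylate and angelic acid are bought. Positions are cited in germacrane numbering (C12 lactone carbonyl, C13 exo-methylene, C14 ester carbon, C15 ring methylene). TBS = tert-butyldimethylsilyl.

**Step 1**
Reactants: 1 (2R,3R)-2,3-dihydroxy-N,N,N′,N′-tetramethylbutanediamide
Product: 2 (4R,5R)-N,N,N′,N′,2,2-hexamethyl-1,3-dioxolane-4,5-dicarboxamide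
Conditions: 2,2-dimethoxypropane, p-TsOH·H2O (cat.), toluene, 80 °C
Reagents that add atoms: 2,2-dimethoxypropane COC(C)(C)OC
Why: Acid-catalysed transketalisation (acetonide formation) ties both hydroxyls into a trans-dioxolane without touching either stereocentre, so C5 and C6 come from the chiral pool.

**Step 2**
Reactants: 2 (4R,5R)-N,N,N′,N′,2,2-hexamethyl-1,3-dioxolane-4,5-dicarboxamide; 3 but-3-en-1-ylmagnesium bromide
Product: 5 (4R,5R)-N,N,2,2-tetramethyl-5-(pent-4-enoyl)-1,3-dioxolane-4-carboxamide, via magnesium hemiaminal 4 (not isolated)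
Conditions: 3 (1.5 equiv), THF, −15 → 0 °C; aq. NH4Cl
Reagents that add atoms: none
Why: Grignard addition to a tertiary amide stops at mono-addition because magnesium hemiaminal 4 survives until work-up and deactivates the second amide, which desymmetrises the C2-symmetric diamide and brings in C1–C3.

**Step 3**
Reactants: 5 (4R,5R)-N,N,2,2-tetramethyl-5-(pent-4-enoyl)-1,3-dioxolane-4-carboxamide
Product: 6 (4R,5S)-5-(hexa-1,5-dien-2-yl)-N,N,2,2-tetramethyl-1,3-dioxolane-4-carboxamide
Conditions: Ph3PCH3Br, KOtBu, THF, 0 °C → rt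
Reagents that add atoms: methyltriphenylphosphonium bromide C[P+](c1ccccc1)(c1ccccc1)c1ccccc1.[Br-]
Why: Wittig methylenation turns the ketone into the C4=C15 methylene; the trans-dioxolane is the thermodynamic isomer, so the α-centre is not at risk (the descriptor changes to S only through CIP priorities).

**Step 4**
Reactants: 6 (4R,5S)-5-(hexa-1,5-dien-2-yl)-N,N,2,2-tetramethyl-1,3-dioxolane-4-carboxamide
Product: 7 [(4S,5S)-5-(hexa-1,5-dien-2-yl)-2,2-dimethyl-1,3-dioxolan-4-yl]methanol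
Conditions: LiEt3BH (2.5 equiv), THF, 0 °C → rt; H2O
Reagents that add atoms: none
Why: LiEt3BH reduces N,N-dialkylamides to primary alcohols by C–N cleavage and leaves the alkenes and the acetonide alone.

**Step 5**
Reactants: 7 [(4S,5S)-5-(hexa-1,5-dien-2-yl)-2,2-dimethyl-1,3-dioxolan-4-yl]methanol
Product: 8 (4R,5S)-5-(hexa-1,5-dien-2-yl)-2,2-dimethyl-1,3-dioxolane-4-carbaldehyde
Conditions: Dess–Martin periodinane, CH2Cl2, 0 °C → rt; used at once
Reagents that add atoms: none
Why: Dess–Martin oxidation gives the α-alkoxy aldehyde under non-basic conditions that do not epimerise C6.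

**Step 6**
Reactants: 8 (4R,5S)-5-(hexa-1,5-dien-2-yl)-2,2-dimethyl-1,3-dioxolane-4-carbaldehyde
Product: 9 methyl (2Z)-3-[(4S,5S)-5-(hexa-1,5-dien-2-yl)-2,2-dimethyl-1,3-dioxolan-4-yl]prop-2-enoate
Conditions: Ph3P=CHCO2Me, MeOH, 0 °C (Z:E about 8:1; Z isomer isolated)
Reagents that add atoms: methyl (triphenylphosphoranylidene)acetate COC(=O)C=P(c1ccccc1)(c1ccccc1)c1ccccc1
Why: Wittig olefination of an α-alkoxy aldehyde with a stabilised ylide in methanol is (Z)-selective, which places the ester cis to C6 as lactonisation requires.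

**Step 7**
Reactants: 9 methyl (2Z)-3-[(4S,5S)-5-(hexa-1,5-dien-2-yl)-2,2-dimethyl-1,3-dioxolan-4-yl]prop-2-enoate
Product: 11 (5S)-5-[(1S)-1-hydroxy-2-methylidenehex-5-en-1-yl]furan-2(5H)-one, via dihydroxy ester 10 (not isolated)
Conditions: p-TsOH·H2O (10 mol%), THF/H2O 5:1, 45 °C
Reagents that add atoms: none
Why: Acetonide hydrolysis releases dihydroxy ester 10, whose C6 hydroxyl lactonises onto the cis ester (five-ring closure preferred over the six-ring alternative through O5), forming the butenolide with C5 and C6 untouched.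

**Step 8**
Reactants: 11 (5S)-5-[(1S)-1-hydroxy-2-methylidenehex-5-en-1-yl]furan-2(5H)-one
Product: 12 (5S)-5-[(1S)-1-(TBSO)-2-methylidenehex-5-en-1-yl]furan-2(5H)-one
Conditions: TBSCl, imidazole, DMAP (cat.), DMF, rt
Reagents that add atoms: tert-butyldimethylsilyl chloride CC(C)(C)[Si](C)(C)Cl
Why: Standard silylation protects the allylic C5 hydroxyl, and imidazole is too weak a base to enolise the butenolide, so C6 is not racemised.

**Step 9**
Reactants: 12 (5S)-5-[(1S)-1-(TBSO)-2-methylidenehex-5-en-1-yl]furan-2(5H)-one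
Product: 14 (3R,4S,5R)-3-(hydroxymethyl)-4-(phenylselanyl)-5-[(1S)-1-(TBSO)-2-methylidenehex-5-en-1-yl]oxolan-2-one, via lithium enolate 13 (not isolated)
Conditions: PhSeLi (from PhSeH, n-BuLi), THF, −78 °C; CH2O (gas), −78 °C; AcOH
Reagents that add atoms: benzeneselenol [SeH]c1ccccc1; formaldehyde C=O
Why: Tandem Michael–aldol reaction (a selenium-mediated Morita–Baylis–Hillman equivalent): soft PhSeLi adds 1,4 anti to the C6 side chain and lithium enolate 13 is trapped by formaldehyde anti to selenium; both new centres are erased in step 10.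

**Step 10**
Reactants: 14 (3R,4S,5R)-3-(hydroxymethyl)-4-(phenylselanyl)-5-[(1S)-1-(TBSO)-2-methylidenehex-5-en-1-yl]oxolan-2-one
Product: 16 (5S)-3-(hydroxymethyl)-5-[(1S)-1-(TBSO)-2-methylidenehex-5-en-1-yl]furan-2(5H)-one, via selenoxide 15 (not isolated)
Conditions: 30% H2O2, pyridine, CH2Cl2, 0 °C → rt
Reagents that add atoms: none
Why: Selenide oxidation and syn-elimination of selenoxide 15 toward the acidic α-hydrogen (not toward oxygen-bearing C6) restores the butenolide double bond.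

**Step 11**
Reactants: 16 (5S)-3-(hydroxymethyl)-5-[(1S)-1-(TBSO)-2-methylidenehex-5-en-1-yl]furan-2(5H)-one
Product: 17 (5S)-3-(bromomethyl)-5-[(1S)-1-(TBSO)-2-methylidenehex-5-en-1-yl]furan-2(5H)-one
Conditions: CBr4, PPh3, CH2Cl2, 0 °C
Reagents that add atoms: carbon tetrabromide BrC(Br)(Br)Br
Why: The Appel reaction converts the primary allylic alcohol into the bromide under neutral conditions that spare the silyl ether and the butenolide.

**Step 12**
Reactants: 18 methyl 2-(bromomethyl)prop-2-enoate; 19 vinylmagnesium bromide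
Product: 20 methyl 2-methylidenepent-4-enoate
Conditions: CuI (10 mol%), THF, −78 → −30 °C
Reagents that add atoms: none
Why: Copper-catalysed SN2′ (addition–elimination) substitution of the bromomethyl acrylate by the vinyl Grignard gives the skipped diene ester.

**Step 13**
Reactants: 20 methyl 2-methylidenepent-4-enoate
Product: 22 methyl 2-methylidene-4-oxobutanoate, via ozonide 21 (not isolated)
Conditions: O3 (1 equiv, Sudan Red 7B end-point), CH2Cl2, −78 °C; PPh3, −78 °C → rt; used crude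
Reagents that add atoms: ozone [O-][O+]=O
Why: Ozonolysis is chemoselective for the electron-rich monosubstituted alkene over the acrylate, and reduction of ozonide 21 gives the β,γ-unsaturated aldehyde, used crude so that it does not isomerise into conjugation.

**Step 14 (key step)**
Reactants: 17 (5S)-3-(bromomethyl)-5-[(1S)-1-(TBSO)-2-methylidenehex-5-en-1-yl]furan-2(5H)-one; 22 methyl 2-methylidene-4-oxobutanoate
Product: 24 methyl (4S)-4-hydroxy-2-methylidene-4-{(2S,3R)-4-methylidene-5-oxo-2-[(1S)-1-(TBSO)-2-methylidenehex-5-en-1-yl]oxolan-3-yl}butanoate, via allylzinc bromide 23 (not isolated)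
Conditions: Zn dust, THF/sat. aq. NH4Cl 3:1, 0 °C → rt
Reagents that add atoms: none
Why: Zinc Barbier carbonyl allylation: allylzinc bromide 23 attacks the aldehyde through its γ-carbon C7 in a closed chair transition state on the face anti to the C6 side chain (C7 = R, trans lactone) with the aldehyde chain equatorial (C8 = S), and the double bond moves out to the exo-methylene.

**Step 15**
Reactants: 24 methyl (4S)-4-hydroxy-2-methylidene-4-{(2S,3R)-4-methylidene-5-oxo-2-[(1S)-1-(TBSO)-2-methylidenehex-5-en-1-yl]oxolan-3-yl}butanoate; 25 angelic acid, (2Z)-2-methylbut-2-enoic acid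
Product: 26 methyl (4R)-2-methylidene-4-{[(2Z)-2-methylbut-2-enoyl]oxy}-4-{(2S,3R)-4-methylidene-5-oxo-2-[(1S)-1-(TBSO)-2-methylidenehex-5-en-1-yl]oxolan-3-yl}butanoate
Conditions: PPh3, DIAD, toluene, 0 °C → rt
Reagents that add atoms: none
Why: Mitsunobu esterification displaces the phosphine-activated hydroxyl by angelate in an SN2 step that inverts C8 to R, and using the acid as nucleophile rather than as an activated acyl donor avoids angelate-to-tiglate isomerisation.

**Step 16**
Reactants: 26 methyl (4R)-2-methylidene-4-{[(2Z)-2-methylbut-2-enoyl]oxy}-4-{(2S,3R)-4-methylidene-5-oxo-2-[(1S)-1-(TBSO)-2-methylidenehex-5-en-1-yl]oxolan-3-yl}butanoate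
Product: 27 methyl (3aR,4R,6E,11S,11aS)-11-(TBSO)-3,10-dimethylidene-4-{[(2Z)-2-methylbut-2-enoyl]oxy}-2-oxo-2,3,3a,4,5,8,9,10,11,11a-decahydrocyclodeca[b]furan-6-carboxylate
Conditions: second-generation Hoveyda–Grubbs catalyst (10 mol%), toluene (1 mM), 80 °C, argon sparge
Reagents that add atoms: none
Why: Ring-closing metathesis joins the terminal vinyl to the acrylate methylene to give the ring-cis (E) C1=C10 enoate, since the other 1,1-disubstituted alkenes could only close to a cyclobutene or a bridgehead alkene and the angelate is inert.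

**Step 17**
Reactants: 27 methyl (3aR,4R,6E,11S,11aS)-11-(TBSO)-3,10-dimethylidene-4-{[(2Z)-2-methylbut-2-enoyl]oxy}-2-oxo-2,3,3a,4,5,8,9,10,11,11a-decahydrocyclodeca[b]furan-6-carboxylate
Product: 28 methyl (3aR,4R,6E,11S,11aS)-11-hydroxy-3,10-dimethylidene-4-{[(2Z)-2-methylbut-2-enoyl]oxy}-2-oxo-2,3,3a,4,5,8,9,10,11,11a-decahydrocyclodeca[b]furan-6-carboxylate
Conditions: HF·pyridine, THF/pyridine, 0 °C → rt
Reagents that add atoms: none
Why: Buffered fluoride desilylation frees the C5 hydroxyl without the base that would attack the α-methylene lactone or isomerise the angelate.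

**Compound list**
1 | (2R,3R)-2,3-dihydroxy-N,N,N′,N′-tetramethylbutanediamide | CN(C)C(=O)[C@H](O)[C@@H](O)C(=O)N(C)C | starting material
2 | (4R,5R)-N,N,N′,N′,2,2-hexamethyl-1,3-dioxolane-4,5-dicarboxamide | CN(C)C(=O)[C@@H]1OC(C)(C)O[C@H]1C(=O)N(C)C | intermediate
3 | but-3-en-1-ylmagnesium bromide | C=CCC[Mg]Br | starting material
4 | bromomagnesium hemiaminal of the mono-adduct (hemiaminal carbon unassigned) | CN(C)C(=O)[C@@H]1OC(C)(C)O[C@H]1C(CCC=C)(O[Mg]Br)N(C)C | intermediate
5 | (4R,5R)-N,N,2,2-tetramethyl-5-(pent-4-enoyl)-1,3-dioxolane-4-carboxamide | CN(C)C(=O)[C@@H]1OC(C)(C)O[C@H]1C(=O)CCC=C | intermediate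
6 | (4R,5S)-5-(hexa-1,5-dien-2-yl)-N,N,2,2-tetramethyl-1,3-dioxolane-4-carboxamide | CN(C)C(=O)[C@@H]1OC(C)(C)O[C@H]1C(=C)CCC=C | intermediate
7 | [(4S,5S)-5-(hexa-1,5-dien-2-yl)-2,2-dimethyl-1,3-dioxolan-4-yl]methanol | OC[C@@H]1OC(C)(C)O[C@H]1C(=C)CCC=C | intermediate
8 | (4R,5S)-5-(hexa-1,5-dien-2-yl)-2,2-dimethyl-1,3-dioxolane-4-carbaldehyde | O=C[C@@H]1OC(C)(C)O[C@H]1C(=C)CCC=C | intermediate
9 | methyl (2Z)-3-[(4S,5S)-5-(hexa-1,5-dien-2-yl)-2,2-dimethyl-1,3-dioxolan-4-yl]prop-2-enoate | COC(=O)/C=C\[C@@H]1OC(C)(C)O[C@H]1C(=C)CCC=C | intermediate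
10 | methyl (2Z,4S,5S)-4,5-dihydroxy-6-methylidenedeca-2,9-dienoate | COC(=O)/C=C\[C@H](O)[C@@H](O)C(=C)CCC=C | intermediate
11 | (5S)-5-[(1S)-1-hydroxy-2-methylidenehex-5-en-1-yl]furan-2(5H)-one | O=C1C=C[C@@H]([C@@H](O)C(=C)CCC=C)O1 | intermediate
12 | (5S)-5-[(1S)-1-{[tert-butyl(dimethyl)silyl]oxy}-2-methylidenehex-5-en-1-yl]furan-2(5H)-one | O=C1C=C[C@@H]([C@@H](O[Si](C)(C)C(C)(C)C)C(=C)CCC=C)O1 | intermediate
13 | lithium (4S,5R)-4-(phenylselanyl)-5-[(1S)-1-(TBSO)-2-methylidenehex-5-en-1-yl]-4,5-dihydrofuran-2-olate | [Li]OC1=C[C@H]([Se]c2ccccc2)[C@@H]([C@@H](O[Si](C)(C)C(C)(C)C)C(=C)CCC=C)O1 | intermediate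
14 | (3R,4S,5R)-3-(hydroxymethyl)-4-(phenylselanyl)-5-[(1S)-1-(TBSO)-2-methylidenehex-5-en-1-yl]oxolan-2-one | O=C1[C@@H](CO)[C@H]([Se]c2ccccc2)[C@@H]([C@@H](O[Si](C)(C)C(C)(C)C)C(=C)CCC=C)O1 | intermediate
15 | selenoxide of 14 (selenium centre unassigned) | O=C1[C@@H](CO)[C@H]([Se](=O)c2ccccc2)[C@@H]([C@@H](O[Si](C)(C)C(C)(C)C)C(=C)CCC=C)O1 | intermediate
16 | (5S)-3-(hydroxymethyl)-5-[(1S)-1-(TBSO)-2-methylidenehex-5-en-1-yl]furan-2(5H)-one | O=C1C(CO)=C[C@@H]([C@@H](O[Si](C)(C)C(C)(C)C)C(=C)CCC=C)O1 | intermediate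
17 | (5S)-3-(bromomethyl)-5-[(1S)-1-(TBSO)-2-methylidenehex-5-en-1-yl]furan-2(5H)-one | O=C1C(CBr)=C[C@@H]([C@@H](O[Si](C)(C)C(C)(C)C)C(=C)CCC=C)O1 | intermediate
18 | methyl 2-(bromomethyl)prop-2-enoate | C=C(CBr)C(=O)OC | starting material
19 | vinylmagnesium bromide | C=C[Mg]Br | starting material
20 | methyl 2-methylidenepent-4-enoate | C=CCC(=C)C(=O)OC | intermediate
21 | methyl 2-[(1,2,4-trioxolan-3-yl)methyl]prop-2-enoate (racemic at the ring carbon) | COC(=O)C(=C)CC1OCOO1 | intermediate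
22 | methyl 2-methylidene-4-oxobutanoate | O=CCC(=C)C(=O)OC | intermediate
23 | bromo({(5S)-2-oxo-5-[(1S)-1-(TBSO)-2-methylidenehex-5-en-1-yl]-2,5-dihydrofuran-3-yl}methyl)zinc | O=C1C(C[Zn]Br)=C[C@@H]([C@@H](O[Si](C)(C)C(C)(C)C)C(=C)CCC=C)O1 | intermediate
24 | methyl (4S)-4-hydroxy-2-methylidene-4-{(2S,3R)-4-methylidene-5-oxo-2-[(1S)-1-(TBSO)-2-methylidenehex-5-en-1-yl]oxolan-3-yl}butanoate | C=C1C(=O)O[C@H]([C@@H](O[Si](C)(C)C(C)(C)C)C(=C)CCC=C)[C@H]1[C@@H](O)CC(=C)C(=O)OC | intermediate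
25 | angelic acid, (2Z)-2-methylbut-2-enoic acid | C/C=C(/C)C(=O)O | starting material
26 | methyl (4R)-2-methylidene-4-{[(2Z)-2-methylbut-2-enoyl]oxy}-4-{(2S,3R)-4-methylidene-5-oxo-2-[(1S)-1-(TBSO)-2-methylidenehex-5-en-1-yl]oxolan-3-yl}butanoate | C=C1C(=O)O[C@H]([C@@H](O[Si](C)(C)C(C)(C)C)C(=C)CCC=C)[C@H]1[C@H](OC(=O)/C(C)=C\C)CC(=C)C(=O)OC | intermediate
27 | methyl (3aR,4R,6E,11S,11aS)-11-{[tert-butyl(dimethyl)silyl]oxy}-3,10-dimethylidene-4-{[(2Z)-2-methylbut-2-enoyl]oxy}-2-oxo-2,3,3a,4,5,8,9,10,11,11a-decahydrocyclodeca[b]furan-6-carboxylate | C=C1C(=O)O[C@H]2[C@H]1[C@H](OC(=O)/C(C)=C\C)C/C(C(=O)OC)=C\CCC(=C)[C@@H]2O[Si](C)(C)C(C)(C)C | intermediate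
28 | methyl (3aR,4R,6E,11S,11aS)-11-hydroxy-3,10-dimethylidene-4-{[(2Z)-2-methylbut-2-enoyl]oxy}-2-oxo-2,3,3a,4,5,8,9,10,11,11a-decahydrocyclodeca[b]furan-6-carboxylate (germacrane 5S,6S,7R,8R) | C=C1C(=O)O[C@H]2[C@H]1[C@H](OC(=O)/C(C)=C\C)C/C(C(=O)OC)=C\CCC(=C)[C@@H]2O | target

**Totals**
Total step count: 17. Longest linear sequence: 15 (steps 1–11 and 14–17).

**Three steps most likely to fail**

Step 14 (Barbier union). The aldehyde 22 can isomerise into conjugation, the allylzinc can ring-open by β-elimination, and the closed transition state delivers the C8 epimer that then needs inversion. The fallback sets out from 17 and comes back at 26. Bromide 17 is stannylated with (Bu3Sn)2 and Pd(PPh3)4 in THF at 50 °C to the allyltributylstannane F1. F1 is added to 22 with BF3·OEt2 in CH2Cl2 at −78 °C; the open antiperiplanar transition state, with the aldehyde chain turned away from C6, gives the (8R)-alcohol F2 directly. F2 is acylated with 25 through its 2,4,6-trichlorobenzoyl mixed anhydride (Et3N, toluene, 80 °C, no DMAP) with retention to give 26, so step 15 is bypassed.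

Step 15 (Mitsunobu with angelic acid at a hindered carbinol flanked by allylic hydrogens, where elimination competes). The fallback sets out from 24 and comes back at 26. Alcohol 24 is converted with ClCH2SO2Cl and pyridine in CH2Cl2 at 0 °C into the chloromethanesulfonate F3. F3 is displaced by caesium angelate (from 25 and Cs2CO3) with 18-crown-6 in toluene at 60 °C, an SN2 reaction with inversion, to give 26.

Step 16 (metathesis to a trisubstituted enoate in a ten-membered ring, where oligomerisation and slow turnover at the acrylate are likely). The fallback sets out from 24 and comes back at 27. The ring is closed before acylation, on the less congested hydroxy ester 24, with the same ruthenium catalyst at high dilution to give the ten-membered (8S)-alcohol F4. F4 is then esterified with 25 under Mitsunobu conditions (PPh3, DIAD, toluene) with inversion to give 27.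

**Further compounds**
F1 | step 14 | tributyl({(5S)-2-oxo-5-[(1S)-1-(TBSO)-2-methylidenehex-5-en-1-yl]-2,5-dihydrofuran-3-yl}methyl)stannane | CCCC[Sn](CCCC)(CCCC)CC1=C[C@@H]([C@@H](O[Si](C)(C)C(C)(C)C)C(=C)CCC=C)OC1=O
F2 | step 14 | methyl (4R)-4-hydroxy-2-methylidene-4-{(2S,3R)-4-methylidene-5-oxo-2-[(1S)-1-(TBSO)-2-methylidenehex-5-en-1-yl]oxolan-3-yl}butanoate (C8 epimer of 24) | C=C1C(=O)O[C@H]([C@@H](O[Si](C)(C)C(C)(C)C)C(=C)CCC=C)[C@H]1[C@H](O)CC(=C)C(=O)OC
F3 | step 15 | chloromethanesulfonate ester of alcohol 24 (C8 configuration as in 24) | C=C1C(=O)O[C@H]([C@@H](O[Si](C)(C)C(C)(C)C)C(=C)CCC=C)[C@H]1[C@@H](OS(=O)(=O)CCl)CC(=C)C(=O)OC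
F4 | step 16 | methyl (3aR,4S,6E,11S,11aS)-4-hydroxy-3,10-dimethylidene-2-oxo-11-(TBSO)-2,3,3a,4,5,8,9,10,11,11a-decahydrocyclodeca[b]furan-6-carboxylate | C=C1C(=O)O[C@H]2[C@H]1[C@@H](O)C/C(C(=O)OC)=C\CCC(=C)[C@@H]2O[Si](C)(C)C(C)(C)C
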